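## Analysis of the target

The target is a 1,2-dioxolane (ring O1–O2–C3–C4–C5) in which both peroxide-bearing carbons are quaternary: C3 carries a methyl group and the CH2CO2H arm, and C5 carries a methyl group and an unbranched fifteen-carbon chain (C1′ to C15′, counted from C5). The chain has six methylenes (C1′–C6′), a conjugated (7′E,9′E)-diene, a doubly allylic C11′H2, an isolated (12′Z)-alkene and a terminal ethyl group. The two stereocentres, C3 (R) and C5 (S), stand in a 1,3-relation across C4; the two methyl groups lie on opposite faces of the ring, so the two CH2 arms are trans as well. The O–O bond excludes catalytic hydrogenation, low-valent metals, strong hydride donors and unhindered phosphines, the CH2C=O unit β to a peroxide oxygen can open the ring by E1cB elimination under strong base, and the skipped triene is prone to autoxidation and double-bond migration. The difficulty lies in the two fully substituted C–O carbons: neither has a hydrogen or a neighbouring stereocentre to steer its formation, and asymmetric oxidation methods do not deliver tertiary dialkyl peroxides. The plan rests on the fact that C3 and C5 are constitutionally alike, each bearing CH3 and a CH2–C unit. With the chain cut back to C1′–C2′, the core is a trans-3,5-dimethyl-1,2-dioxolane-3,5-diacetate with a twofold (C2) axis through C4 and the O–O midpoint, so its two ester arms are equivalent.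

## Retrosynthetic reasoning

**28 ⇒ 27.** The carboxylic acid is unmasked last from methyl ester 27, so that no acidic proton or carboxylate is present while carbanions are used on the chain.

**27 ⇒ 22 + 25.** The chain is cut at C9′=C10′ rather than at C7′=C8′. This pairs an α,β-unsaturated aldehyde (22) with a saturated alkyl heteroaryl sulfone (25), the combination in which this olefination is most dependably E-selective. Carbons C10′–C15′ and the (12′Z)-alkene then come unchanged from the commercial alcohol 23 through sulfide 24. The sulfone can be metalated (26) before the peroxy ester is added, so no free amide base meets the CH2CO2Me group. The forward reaction has to make the 9′E bond without disturbing 7′E or 12′Z.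

**22 ⇒ 20 + 21.** C7′=C8′ is cut to the saturated aldehyde 20 and the stabilised two-carbon ylide 21. A stabilised ylide needs no base and gives the E-enal.

**20 ⇒ 12 + 15.** The spacer C3′–C7′ is traced to 5-bromopentan-1-ol 13 (through 14, 15 and ylide 16). The C2′–C3′ bond is made as an alkene (17) and then saturated (18), because olefination followed by concerted hydrogen transfer joins two sp3 carbons without touching an O–O bond. The silyl ether is afterwards exchanged for the aldehyde (19, 20).

**12 ⇒ 10.** The C2′ aldehyde comes from the carboxylic acid arm of monoacid 10 through alcohol 11. An acid can be reduced beside a methyl ester, and this is the point at which the two arms, equivalent until then, become the chain and the future acetic acid.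

**10 ⇒ 9.** Monoacid 10 is traced to the racemic trans diester 9. Because the arms of each enantiomer of 9 are equivalent, a hydrolase only has to tell the enantiomers apart. One operation then supplies the absolute configuration and differentiates the arms.

**9 ⇒ 4 + two molecules of 7 (key disconnection).** Both exocyclic C–CH2 bonds at C3 and C5 are cut. This leaves a peroxide ring with a leaving group on each quaternary carbon (4) and two acetate nucleophiles (7). The cut is made here because it is the only one that uses the hidden symmetry: both quaternary centres come from one reaction on a ring that is already closed. The forward reaction has to ionise each peroxyketal carbon in turn without losing the peroxide and add the second arm trans to the first.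

**4 ⇒ 3 ⇒ 1 + 2, and 7 ⇐ 5.** The bis-peroxyketal 4 is the methyl ketal of diol 3, the adduct of pentane-2,4-dione 1 and hydrogen peroxide 2. The ketene acetal 7 comes from methyl acetate 5 through enolate 6. The risk of the route is thereby concentrated in the key step.

## Alternatives that were turned down

**Alternative 1:** *Disconnection.* C4–C5 and O2–C3 are cut. The ring is assembled from a peroxycarbenium ion at C5 that already carries the methyl group and C1′–C7′, and an alkene that supplies C4, C3, the C3 methyl and a two-carbon oxygenated arm. The two building blocks are the silyl peroxyketal 8-methoxy-8-[(triethylsilyl)peroxy]nonyl acetate A2 and the alkene tert-butyl[(3-methylbut-3-en-1-yl)oxy]diphenylsilane A3.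
*Forward key step.* SnCl4 (or TiCl4) removes methoxide from A2 to give the peroxycarbenium ion. The CH2 terminus of A3 attacks this cation, and the silylperoxy oxygen traps the tertiary cation so formed. The product would be racemic 7-[(3S,5S)-5-(2-{[tert-butyl(diphenyl)silyl]oxy}ethyl)-3,5-dimethyl-1,2-dioxolan-3-yl]heptyl acetate A1.
*For it.* The annulation is convergent and of a type established for simple peroxycarbenium ions and 1,1-disubstituted alkenes. Because A2 already holds seven chain carbons, later chain work shrinks to the triene. On step economy after ring formation it is stronger than the chosen plan, which builds C3′–C7′ afterwards.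
*Against it.* Each new quaternary centre carries a methyl and a primary alkyl group, and the ring closes through an open tertiary cation derived from A3, so nothing distinguishes cis from trans. A1 is racemic, has no symmetry and no functional group near a stereocentre, so resolution would fall to chromatography on a chiral phase. The C3 arm arrives as a silyl ether and needs two late oxidations.
*Comparison.* The chosen plan shares the cis/trans problem in principle, but it offers an ester arm that can bias the second addition, a twofold-symmetric diester that is easy to resolve, and an acid arm at the right oxidation level from the key step on.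

**Alternative 2:** *Disconnection.* Both C–O bonds of the peroxide (C5–O1 and O2–C3) are cut, tracing the ring to hydrogen peroxide 2 and the twofold-symmetric bis-oxetane 2,2′-methanediylbis[(2R)-2-methyloxetane] A5.
*Forward key step.* With Me3SiOTf or Yb(OTf)3, anhydrous 2 opens one oxetane of A5 at its tertiary carbon with inversion. The hydroperoxide so formed opens the second oxetane 5-exo, again with inversion, to give 2,2′-[(3S,5S)-3,5-dimethyl-1,2-dioxolane-3,5-diyl]diethanol A4.
*For it.* It is the only one of the four plans in which relative and absolute configuration of the ring are carried over from the precursor by stereospecific substitution, with no diastereomer separation and no resolution. On stereocontrol it is clearly stronger than the chosen route. The symmetry of A4 also means that mono-functionalisation of either arm gives one compound.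
*Against it.* A5, with two enantiopure tertiary ether centres, is itself a multistep target and moves the stereochemical problem rather than removing it. Inversion at a tertiary oxetane carbon competes with ionisation, which would erode the advantage claimed. Anhydrous 2 with strong Lewis acids is a handling hazard, and A4 still needs statistical monoprotection and a two-stage oxidation of one arm.
*Comparison.* The chosen plan gives up built-in stereocontrol and pays with one separation and one resolution. In return it reaches its key-step precursor in two steps from bulk chemicals and delivers both arms as esters.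

**Alternative 3:** *Disconnection.* The bond between the CH2 carbon on C3 and the ester carbon is cut together with O2–C3. The C5 centre is set beforehand in tert-butyl{[(3R)-3-hydroperoxy-3,5-dimethylhex-5-en-1-yl]oxy}diphenylsilane A7, and the ester carbon comes from monomethyl oxalate A8.
*Forward key step.* Anodic decarboxylation of A8 gives the methoxycarbonyl radical, which adds to the alkene CH2 of A7. Oxidation of the tertiary C3 radical to the cation and 5-exo capture by the C5 hydroperoxide would give methyl 2-[(3R,5S)-5-(2-{[tert-butyl(diphenyl)silyl]oxy}ethyl)-3,5-dimethyl-1,2-dioxolan-3-yl]acetate A6.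
*For it.* In A6 the ester arm stands at the correct oxidation level and the two arms are differentiated from the outset. No resolution is needed if A7 is enantiopure, and A8 is a cheap one-carbon radical source. On the first two points it is stronger than the chosen plan.
*Against it.* A free tertiary hydroperoxide is itself oxidised at an anode and is a good hydrogen-atom donor towards the acyl-type radical. The tertiary carbon radical can attack the O–O bond before it is oxidised. The C3 configuration again depends on 1,3-induction between a methyl and a primary alkyl group. An enantiopure tertiary hydroperoxide such as A7 has no direct asymmetric synthesis.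
*Comparison.* Several untested events are stacked in one step, whereas the chosen key step extends a known substitution by one iteration on a precursor made in two steps.

Key step: step 4

Assumption: pig liver esterase hydrolyses the (3R,5R) enantiomer of 9 faster than the (3S,5S) enantiomer. This cannot be predicted for ester groups β to quaternary centres; it is to be settled by a hydrolase screen, and the absolute configuration of 10 is to be assigned by X-ray analysis of a heavy-atom derivative before step 6.

Remark on handling: 3 and 4 are small peroxides with a high active-oxygen content; they are to be kept in solution and never distilled.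

## Route

Step 1
Reactants: 1 pentane-2,4-dione; 2 hydrogen peroxide
Product: 3 3,5-dimethyl-1,2-dioxolane-3,5-diol (cis/trans mixture)
Conditions: 30% aq. H2O2 (1.0 equiv), 0 °C → rt, no added acid
Reagents that add atoms: none
Why: Twofold peroxyhemiketal formation: H2O2 adds to one carbonyl group and the hydroperoxide closes onto the second, giving the five-membered cyclic peroxide that is the long-known first adduct of this β-diketone. One equivalent of oxidant without strong acid avoids hydroperoxy and bridged tetraoxane products; the two hemiketal centres need no control because both are ionised in step 4.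

Step 2
Reactants: 3 3,5-dimethyl-1,2-dioxolane-3,5-diol
Product: 4 3,5-dimethoxy-3,5-dimethyl-1,2-dioxolane (cis/trans mixture)
Conditions: MeOH, HC(OMe)3, TsOH·H2O (cat.), 0 °C → rt; then NaHCO3
Reagents that add atoms: methanol, CO
Why: Acid-catalysed exchange of peroxyhemiketal to peroxyketal through the peroxycarbenium ion, the usual way from 3-hydroxy- to 3-alkoxy-1,2-dioxolanes; the orthoester removes the water formed.

Step 3
Reactants: 5 methyl acetate
Product: 7 tert-butyl[(1-methoxyethenyl)oxy]dimethylsilane, via lithium 1-methoxyethenolate 6 (not isolated)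
Conditions: LiN(iPr)2, THF, −78 °C; then tBuMe2SiCl, DMPU, −78 °C → rt; distillation
Reagents that add atoms: tert-butyl(chloro)dimethylsilane, CC(C)(C)[Si](C)(C)Cl
Why: Kinetic ester enolisation and O-silylation in a dipolar cosolvent give the silyl ketene acetal; the tert-butyldimethylsilyl group makes it stable enough to distil and store.

Step 4
Reactants: 4 3,5-dimethoxy-3,5-dimethyl-1,2-dioxolane; 7 tert-butyl[(1-methoxyethenyl)oxy]dimethylsilane (two molecules are incorporated)
Product: 9 dimethyl 2,2′-[(3R*,5R*)-3,5-dimethyl-1,2-dioxolane-3,5-diyl]diacetate (racemate; arms trans), via mono-alkylated peroxyketal 8 (not isolated)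
Conditions: 7 (4 equiv), TiCl4 (2.5 equiv), CH2Cl2, −78 °C; aq. NaHCO3; chromatography to remove the meso (cis) isomer
Reagents that add atoms: none
Why: Proposed new method: TiCl4 binds and removes the methoxy group at one peroxyketal carbon of 4 to give a ring peroxycarbenium ion (C=O+–O), which 7 attacks at carbon to give 8; the second peroxyketal carbon then ionises in the same way and a second molecule of 7 adds, so that the C3–CH2 and C5–CH2 bonds are both made in one flask, the closest known reaction type being the TiCl4- or SnCl4-mediated substitution at the single peroxyketal carbon of 3-alkoxy-1,2-dioxolanes by silyl ketene acetals, silyl enol ethers and allylsilanes. No ring is closed in this step: the dioxolane is already present and has to survive, which it should, because ionisation of an endocyclic C–OO bond can be reversed by the tethered peroxide whereas loss of methoxide to TiCl4 cannot. Both isomers of 4 and both epimers of 8 converge, since each reacting carbon passes through a planar cation. The first new stereocentre forms without bias; the second is set relative to it by 1,3-induction across C4, the nucleophile entering the cation on the face anti to the CH2CO2Me arm, which is larger than methyl and whose ester carbonyl (free or bound to TiCl4) can lean over its own face. The step therefore needs trans over cis selectivity, and it needs both ionisations to proceed by loss of methoxide and not of the peroxide; an excess of 7 at −78 °C keeps each cation short-lived. The trans product is the racemate of the twofold-symmetric diester 9 and a diastereomer of the meso cis isomer, so the two should separate on silica and be told apart by the C4 methylene, whose two hydrogens are equivalent only in 9. Absolute configuration is not addressed here and is left to step 5.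

Step 5
Reactants: 9 dimethyl 2,2′-[(3R*,5R*)-3,5-dimethyl-1,2-dioxolane-3,5-diyl]diacetate (racemate)
Product: 10 2-[(3R,5R)-5-(2-methoxy-2-oxoethyl)-3,5-dimethyl-1,2-dioxolan-3-yl]acetic acid
Conditions: pig liver esterase, KH2PO4/K2HPO4 buffer (0.3 M, pH 7.5)/acetone 9:1, 25 °C, stopped short of half conversion; extraction at pH 8 (removes the (3S,5S) diester), then at pH 3
Reagents that add atoms: water, O
Why: Enzymatic kinetic resolution by enantioselective ester hydrolysis: the two ester arms of each enantiomer of 9 are equivalent, so either hydrolysis gives the same monoacid and the enzyme only has to tell the enantiomers apart. The carboxylate formed is a poor substrate, which should stop the reaction at the monoacid; no stereocentre is formed, the (3R,5R) series is selected.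

Step 6
Reactants: 10 2-[(3R,5R)-5-(2-methoxy-2-oxoethyl)-3,5-dimethyl-1,2-dioxolan-3-yl]acetic acid
Product: 11 methyl 2-[(3R,5S)-5-(2-hydroxyethyl)-3,5-dimethyl-1,2-dioxolan-3-yl]acetate
Conditions: BH3·SMe2, THF, 0 °C → rt; then H2O
Reagents that add atoms: none
Why: Chemoselective borane reduction of a carboxylic acid beside a methyl ester through the acyloxyborane; the electrophilic hydride should not attack the hindered di-tertiary O–O bond at this temperature. The descriptor at C5 changes from R to S only because the ligand ranking changes.

Step 7
Reactants: 11 methyl 2-[(3R,5S)-5-(2-hydroxyethyl)-3,5-dimethyl-1,2-dioxolan-3-yl]acetate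
Product: 12 methyl 2-[(3R,5R)-3,5-dimethyl-5-(2-oxoethyl)-1,2-dioxolan-3-yl]acetate
Conditions: Dess–Martin periodinane, CH2Cl2, 0 °C → rt; used without chromatography
Reagents that add atoms: none
Why: Hypervalent-iodine oxidation of a primary alcohol under non-basic, non-reducing conditions; the β-peroxy aldehyde is taken on crude because base or long contact with silica could open the ring by elimination. The descriptor at C5 is R again by ligand ranking only.

Step 8
Reactants: 13 5-bromopentan-1-ol
Product: 14 [(5-bromopentyl)oxy](tert-butyl)dimethylsilane
Conditions: tBuMe2SiCl, imidazole, CH2Cl2, 0 °C → rt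
Reagents that add atoms: tert-butyl(chloro)dimethylsilane, CC(C)(C)[Si](C)(C)Cl
Why: Standard silylation of a primary alcohol; the silyl ether survives ylide formation and diimide and is removed later without base.

Step 9
Reactants: 14 [(5-bromopentyl)oxy](tert-butyl)dimethylsilane
Product: 15 (5-{[tert-butyl(dimethyl)silyl]oxy}pentyl)triphenylphosphonium bromide
Conditions: PPh3, MeCN, reflux
Reagents that add atoms: triphenylphosphine, c1ccc(cc1)P(c1ccccc1)c1ccccc1
Why: SN2 quaternisation of a primary bromide by the phosphine gives the Wittig salt carrying C3′–C7′.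

Step 10
Reactants: 12 methyl 2-[(3R,5R)-3,5-dimethyl-5-(2-oxoethyl)-1,2-dioxolan-3-yl]acetate; 15 (5-{[tert-butyl(dimethyl)silyl]oxy}pentyl)triphenylphosphonium bromide
Product: 17 methyl 2-[(3R,5S)-5-[(2Z)-7-{[tert-butyl(dimethyl)silyl]oxy}hept-2-en-1-yl]-3,5-dimethyl-1,2-dioxolan-3-yl]acetate, via phosphorus ylide 16 (not isolated)
Conditions: 15, NaN(SiMe3)2 (slightly less than 15), THF, −78 → 0 °C; then 12, −78 → −20 °C
Reagents that add atoms: none
Why: Wittig olefination with a non-stabilised ylide forms C2′=C3′, mainly Z, which is of no consequence because the alkene is reduced next. Base kept below the amount of salt and addition of the aldehyde to the preformed ylide at −78 °C favour carbonyl addition over enolisation of the β-peroxy aldehyde.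

Step 11
Reactants: 17 methyl 2-[(3R,5S)-5-[(2Z)-7-{[tert-butyl(dimethyl)silyl]oxy}hept-2-en-1-yl]-3,5-dimethyl-1,2-dioxolan-3-yl]acetate
Product: 18 methyl 2-[(3R,5S)-5-(7-{[tert-butyl(dimethyl)silyl]oxy}heptyl)-3,5-dimethyl-1,2-dioxolan-3-yl]acetate
Conditions: KO2CN=NCO2K, AcOH, MeOH, 0 °C → rt (repeated charges)
Reagents that add atoms: none
Why: Diimide reduction: concerted syn transfer of H2 to the non-polarised C=C. The O–O bond, the ester and the silyl ether are not reduced, which is why this replaces catalytic hydrogenation.

Step 12
Reactants: 18 methyl 2-[(3R,5S)-5-(7-{[tert-butyl(dimethyl)silyl]oxy}heptyl)-3,5-dimethyl-1,2-dioxolan-3-yl]acetate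
Product: 19 methyl 2-[(3R,5S)-5-(7-hydroxyheptyl)-3,5-dimethyl-1,2-dioxolan-3-yl]acetate
Conditions: HF·pyridine, THF/pyridine, 0 °C → rt
Reagents that add atoms: none
Why: Fluoride cleavage of the primary silyl ether under buffered, weakly acidic conditions, chosen over basic fluoride sources to spare the β-peroxy ester.

Step 13
Reactants: 19 methyl 2-[(3R,5S)-5-(7-hydroxyheptyl)-3,5-dimethyl-1,2-dioxolan-3-yl]acetate
Product: 20 methyl 2-[(3R,5S)-3,5-dimethyl-5-(7-oxoheptyl)-1,2-dioxolan-3-yl]acetate
Conditions: Dess–Martin periodinane, CH2Cl2, 0 °C → rt
Reagents that add atoms: none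
Why: Same non-reducing alcohol oxidation as in step 7; this aldehyde is remote from the peroxide and can be purified normally.

Step 14
Reactants: 20 methyl 2-[(3R,5S)-3,5-dimethyl-5-(7-oxoheptyl)-1,2-dioxolan-3-yl]acetate; 21 (triphenyl-λ5-phosphanylidene)acetaldehyde
Product: 22 methyl 2-[(3R,5S)-3,5-dimethyl-5-[(7E)-9-oxonon-7-en-1-yl]-1,2-dioxolan-3-yl]acetate
Conditions: 21 (1.3 equiv), toluene, 70 °C
Reagents that add atoms: none
Why: Wittig reaction with a stabilised formyl ylide needs no base and should give the E-enal, fixing C7′=C8′. A small excess of 21 limits a second homologation, and the di-tertiary peroxide should tolerate this temperature.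

Step 15
Reactants: 23 (3Z)-hex-3-en-1-ol
Product: 24 5-{[(3Z)-hex-3-en-1-yl]sulfanyl}-1-phenyl-1H-tetrazole
Conditions: 1-phenyl-1H-tetrazole-5-thiol, PPh3, iPrO2CN=NCO2iPr, THF, 0 °C → rt
Reagents that add atoms: 1-phenyl-1H-tetrazole-5-thiol, Sc1nnnn1-c1ccccc1
Why: Mitsunobu thioetherification of a primary alcohol; the Z alkene, which becomes C12′=C13′, is not involved.

Step 16
Reactants: 24 5-{[(3Z)-hex-3-en-1-yl]sulfanyl}-1-phenyl-1H-tetrazole; 2 hydrogen peroxide
Product: 25 5-{[(3Z)-hex-3-en-1-yl]sulfonyl}-1-phenyl-1H-tetrazole
Conditions: 30% aq. H2O2, (NH4)6Mo7O24·4H2O (cat.), EtOH, 0 °C → rt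
Reagents that add atoms: none
Why: Molybdenum-catalysed oxidation of sulfide to sulfone by H2O2; the peroxo complex formed from (NH4)6Mo7O24 oxidises sulfur much faster than it epoxidises an isolated 1,2-disubstituted alkene.

Step 17
Reactants: 22 methyl 2-[(3R,5S)-3,5-dimethyl-5-[(7E)-9-oxonon-7-en-1-yl]-1,2-dioxolan-3-yl]acetate; 25 5-{[(3Z)-hex-3-en-1-yl]sulfonyl}-1-phenyl-1H-tetrazole
Product: 27 methyl 2-[(3R,5S)-3,5-dimethyl-5-[(7E,9E,12Z)-pentadeca-7,9,12-trien-1-yl]-1,2-dioxolan-3-yl]acetate, via potassium sulfonyl carbanion 26 (not isolated)
Conditions: 25 (1.3 equiv), KN(SiMe3)2 (1.25 equiv), DME, −55 °C; then 22, −55 °C → rt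
Reagents that add atoms: none
Why: Julia–Kocienski olefination: the preformed carbanion adds to the enal, and Smiles rearrangement followed by loss of SO2 and the tetrazololate forms C9′=C10′. The E geometry is expected from the anti-selective addition and antiperiplanar elimination usual for 1-phenyltetrazolyl sulfones with potassium in DME; the 12′Z alkene comes unchanged from 23. Because the sulfone is metalated first, no amide base meets the peroxy ester.

Step 18
Reactants: 27 methyl 2-[(3R,5S)-3,5-dimethyl-5-[(7E,9E,12Z)-pentadeca-7,9,12-trien-1-yl]-1,2-dioxolan-3-yl]acetate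
Product: 28 2-[(3R,5S)-3,5-dimethyl-5-[(7E,9E,12Z)-pentadeca-7,9,12-trien-1-yl]-1,2-dioxolan-3-yl]acetic acid
Conditions: LiOH, THF/MeOH/H2O, 0 °C → rt, argon, dark; then 1 M HCl to pH 4 at 0 °C
Reagents that add atoms: lithium hydroxide, [Li+].[OH-]
Why: Saponification of the methyl ester by acyl substitution; hydroxide in aqueous medium attacks the ester carbonyl rather than enolising it, so the β-peroxide should stay closed. Mild acidification at low temperature under argon protects the skipped triene.

## Compound list

1 | pentane-2,4-dione | CC(=O)CC(C)=O | starting material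
2 | hydrogen peroxide | OO | starting material
3 | 3,5-dimethyl-1,2-dioxolane-3,5-diol (cis/trans mixture) | CC1(O)CC(C)(O)OO1 | intermediate
4 | 3,5-dimethoxy-3,5-dimethyl-1,2-dioxolane (cis/trans mixture) | COC1(C)CC(C)(OC)OO1 | intermediate
5 | methyl acetate | COC(C)=O | starting material
6 | lithium 1-methoxyethenolate | [Li+].[O-]C(=C)OC | intermediate (not isolated)
7 | tert-butyl[(1-methoxyethenyl)oxy]dimethylsilane | C=C(OC)O[Si](C)(C)C(C)(C)C | intermediate
8 | methyl 2-(5-methoxy-3,5-dimethyl-1,2-dioxolan-3-yl)acetate (racemic; both diastereomers) | COC(=O)CC1(C)CC(C)(OC)OO1 | intermediate (not isolated)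
9 | dimethyl 2,2′-[(3R*,5R*)-3,5-dimethyl-1,2-dioxolane-3,5-diyl]diacetate (racemate; the (3R,5R) enantiomer is drawn) | COC(=O)C[C@@]1(C)C[C@](C)(CC(=O)OC)OO1 | intermediate
10 | 2-[(3R,5R)-5-(2-methoxy-2-oxoethyl)-3,5-dimethyl-1,2-dioxolan-3-yl]acetic acid | OC(=O)C[C@@]1(C)C[C@](C)(CC(=O)OC)OO1 | intermediate
11 | methyl 2-[(3R,5S)-5-(2-hydroxyethyl)-3,5-dimethyl-1,2-dioxolan-3-yl]acetate | OCC[C@@]1(C)C[C@](C)(CC(=O)OC)OO1 | intermediate
12 | methyl 2-[(3R,5R)-3,5-dimethyl-5-(2-oxoethyl)-1,2-dioxolan-3-yl]acetate | O=CC[C@@]1(C)C[C@](C)(CC(=O)OC)OO1 | intermediate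
13 | 5-bromopentan-1-ol | OCCCCCBr | starting material
14 | [(5-bromopentyl)oxy](tert-butyl)dimethylsilane | CC(C)(C)[Si](C)(C)OCCCCCBr | intermediate
15 | (5-{[tert-butyl(dimethyl)silyl]oxy}pentyl)triphenylphosphonium bromide | CC(C)(C)[Si](C)(C)OCCCCC[P+](c1ccccc1)(c1ccccc1)c1ccccc1.[Br-] | intermediate
16 | tert-butyldimethyl{[5-(triphenyl-λ5-phosphanylidene)pentyl]oxy}silane | CC(C)(C)[Si](C)(C)OCCCCC=P(c1ccccc1)(c1ccccc1)c1ccccc1 | intermediate (not isolated)
17 | methyl 2-[(3R,5S)-5-[(2Z)-7-{[tert-butyl(dimethyl)silyl]oxy}hept-2-en-1-yl]-3,5-dimethyl-1,2-dioxolan-3-yl]acetate | CC(C)(C)[Si](C)(C)OCCCC/C=C\C[C@@]1(C)C[C@](C)(CC(=O)OC)OO1 | intermediate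
18 | methyl 2-[(3R,5S)-5-(7-{[tert-butyl(dimethyl)silyl]oxy}heptyl)-3,5-dimethyl-1,2-dioxolan-3-yl]acetate | CC(C)(C)[Si](C)(C)OCCCCCCC[C@@]1(C)C[C@](C)(CC(=O)OC)OO1 | intermediate
19 | methyl 2-[(3R,5S)-5-(7-hydroxyheptyl)-3,5-dimethyl-1,2-dioxolan-3-yl]acetate | OCCCCCCC[C@@]1(C)C[C@](C)(CC(=O)OC)OO1 | intermediate
20 | methyl 2-[(3R,5S)-3,5-dimethyl-5-(7-oxoheptyl)-1,2-dioxolan-3-yl]acetate | O=CCCCCCC[C@@]1(C)C[C@](C)(CC(=O)OC)OO1 | intermediate
21 | (triphenyl-λ5-phosphanylidene)acetaldehyde | O=CC=P(c1ccccc1)(c1ccccc1)c1ccccc1 | starting material
22 | methyl 2-[(3R,5S)-3,5-dimethyl-5-[(7E)-9-oxonon-7-en-1-yl]-1,2-dioxolan-3-yl]acetate | O=C/C=C/CCCCCC[C@@]1(C)C[C@](C)(CC(=O)OC)OO1 | intermediate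
23 | (3Z)-hex-3-en-1-ol | CC/C=C\CCO | starting material
24 | 5-{[(3Z)-hex-3-en-1-yl]sulfanyl}-1-phenyl-1H-tetrazole | CC/C=C\CCSc1nnnn1-c1ccccc1 | intermediate
25 | 5-{[(3Z)-hex-3-en-1-yl]sulfonyl}-1-phenyl-1H-tetrazole | CC/C=C\CCS(=O)(=O)c1nnnn1-c1ccccc1 | intermediate
26 | potassium (3Z)-1-[(1-phenyl-1H-tetrazol-5-yl)sulfonyl]hex-3-en-1-ide | [K+].CC/C=C\C[CH-]S(=O)(=O)c1nnnn1-c1ccccc1 | intermediate (not isolated)
27 | methyl 2-[(3R,5S)-3,5-dimethyl-5-[(7E,9E,12Z)-pentadeca-7,9,12-trien-1-yl]-1,2-dioxolan-3-yl]acetate | CC/C=C\C/C=C/C=C/CCCCCC[C@@]1(C)C[C@](C)(CC(=O)OC)OO1 | intermediate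
28 | 2-[(3R,5S)-3,5-dimethyl-5-[(7E,9E,12Z)-pentadeca-7,9,12-trien-1-yl]-1,2-dioxolan-3-yl]acetic acid | CC/C=C\C/C=C/C=C/CCCCCC[C@@]1(C)C[C@](C)(CC(=O)O)OO1 | target

## Step count and least certain steps

Total step count: 18. Longest linear sequence: 13 steps (1, 2, 4, 5, 6, 7, 10, 11, 12, 13, 14, 17, 18).

**Step 4 (key step, proposed new method).**
- What may go wrong: ionisation in the wrong sense (C–OO cleavage) with loss of hydrogen peroxide, leaving non-peroxidic Mukaiyama-type products of the diketone. The second substitution may stall once the first ester binds the Lewis acid. The second addition may lack facial bias, so that the meso isomer forms in similar amount. The last of these costs material only, since 4 and 7 come from bulk chemicals in three steps.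
- Fallback (known chemistry; sets out from pentane-2,4-dione 1 and ketene acetal 7, comes back at 9): only one peroxyketal carbon is ionised, which is the established case. 1 is converted with HC(OMe)3/MeOH/TsOH into (3E)-4-methoxypent-3-en-2-one F1. Addition of CH2=CHCH2MgBr and acidic work-up (1,2-addition, hydrolysis, loss of methanol) gives 4-methylhepta-3,6-dien-2-one F2. Conjugate addition of hydrogen peroxide 2 (cat. LiOH, MeOH, 0 °C; any epoxide formed beside it is removed) with ring closure gives 3,5-dimethyl-5-(prop-2-en-1-yl)-1,2-dioxolan-3-ol F3. MeOH/TsOH gives 3-methoxy-3,5-dimethyl-5-(prop-2-en-1-yl)-1,2-dioxolane F4. TiCl4 and 7 then give methyl 2-[(3R*,5S*)-3,5-dimethyl-5-(prop-2-en-1-yl)-1,2-dioxolan-3-yl]acetate F5 after separation from its cis isomer. Ozonolysis of the allyl group in CH2Cl2/MeOH at −78 °C followed by Ac2O/Et3N turns it into the second CH2CO2Me arm, that is into 9.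

**Step 5.**
- What may go wrong: insufficient discrimination between the enantiomers, because the stereocentres are quaternary and two bonds from the reacting carbonyl, or preference for the wrong enantiomer.
- Fallback (sets out from 9, comes back at 10): racemic 9 is separated by preparative chromatography on a polysaccharide-carbamate chiral phase. The (3R,5R) enantiomer is then monosaponified with one equivalent of LiOH; the arms are equivalent, so only over- and under-hydrolysed material has to be removed. If the enzyme is selective but prefers the (3S,5S) enantiomer, the hydrolysis is run beyond half conversion and the recovered (3R,5R)-9 is monosaponified in the same way.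

**Step 10.**
- What may go wrong: enolisation of the β-peroxy aldehyde 12 by the basic ylide, followed by E1cB opening of the dioxolane.
- Fallback (sets out from 12, comes back at 19): 12 is heated with the non-basic stabilised ylide 21 (toluene, 60 °C) to give methyl 2-[(3R,5S)-3,5-dimethyl-5-[(2E)-4-oxobut-2-en-1-yl]-1,2-dioxolan-3-yl]acetate F6. In F6 the CH2 next to the peroxide carbon is only vinylogously activated, and its γ-deprotonation should be slow compared with ylide addition to the unhindered enal carbonyl at −78 °C. F6 is olefinated at −78 °C with the ylide from commercial (3-hydroxypropyl)triphenylphosphonium bromide F7 (two equivalents of NaN(SiMe3)2) to give methyl 2-[(3R,5S)-5-[(2E,4Z)-7-hydroxyhepta-2,4-dien-1-yl]-3,5-dimethyl-1,2-dioxolan-3-yl]acetate F8. Diimide under the conditions of step 11, in larger excess, saturates both double bonds and gives 19 directly.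

**Step 17.**
- What may go wrong: incomplete E selectivity at C9′=C10′, since conjugated aldehydes are less selective than saturated ones with this sulfone class, and a difficult separation of the 9′Z isomer (AgNO3-impregnated silica or preparative HPLC at the ester stage).
- Fallback (sets out from aldehyde 20 and alcohol 23, comes back at 27): both diene double bonds are taken from building blocks of fixed geometry and joined by a stereospecific coupling. 20 is homologated with dimethyl (1-diazo-2-oxopropyl)phosphonate (K2CO3, MeOH) to methyl 2-[(3R,5S)-3,5-dimethyl-5-(oct-7-yn-1-yl)-1,2-dioxolan-3-yl]acetate F9. Hydroboration with 4,4,5,5-tetramethyl-1,3,2-dioxaborolane and catalytic Cp2Zr(H)Cl gives the (E)-alkenylboronate methyl 2-[(3R,5S)-3,5-dimethyl-5-[(7E)-8-(4,4,5,5-tetramethyl-1,3,2-dioxaborolan-2-yl)oct-7-en-1-yl]-1,2-dioxolan-3-yl]acetate F10. Separately, 23 is oxidised (Dess–Martin periodinane) to (3Z)-hex-3-enal F11, and Takai olefination (CrCl2, CHI3) gives (1E,4Z)-1-iodohepta-1,4-diene F12; the divalent chromium never meets the peroxide. Suzuki coupling of F10 with F12 (Pd(PPh3)4, aq. K3PO4, THF, rt) forms C8′–C9′ with retention at both partners and gives 27; the di-tertiary peroxide should be slow to react with PPh3 at room temperature.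

**Step 18.**
- What may go wrong: enolisation of the ester with E1cB opening of the ring, or base-induced migration of the skipped double bonds.
- Fallback (sets out from 27, comes back at 28): hydrolysis at pH 7 to 7.5 with the esterase of step 5 or a lipase in buffer/cosolvent, which replaces hydroxide by an acyl-enzyme pathway at neutral pH. The enzyme will already have accepted this kind of ester arm in the (3R,5R) series.

## Further compounds

F1 | step 4 | (3E)-4-methoxypent-3-en-2-one | CO/C(C)=C/C(C)=O
F2 | step 4 | 4-methylhepta-3,6-dien-2-one (E/Z mixture) | CC(=O)C=C(C)CC=C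
F3 | step 4 | 3,5-dimethyl-5-(prop-2-en-1-yl)-1,2-dioxolan-3-ol (racemic; both diastereomers) | CC1(O)CC(C)(CC=C)OO1
F4 | step 4 | 3-methoxy-3,5-dimethyl-5-(prop-2-en-1-yl)-1,2-dioxolane (racemic; both diastereomers) | COC1(C)CC(C)(CC=C)OO1
F5 | step 4 | methyl 2-[(3R*,5S*)-3,5-dimethyl-5-(prop-2-en-1-yl)-1,2-dioxolan-3-yl]acetate (racemate; arms trans; one enantiomer drawn) | C=CC[C@@]1(C)C[C@](C)(CC(=O)OC)OO1
F0 | step 5 | none | none
F6 | step 10 | methyl 2-[(3R,5S)-3,5-dimethyl-5-[(2E)-4-oxobut-2-en-1-yl]-1,2-dioxolan-3-yl]acetate | O=C/C=C/C[C@@]1(C)C[C@](C)(CC(=O)OC)OO1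
F7 | step 10 | (3-hydroxypropyl)triphenylphosphonium bromide | OCCC[P+](c1ccccc1)(c1ccccc1)c1ccccc1.[Br-]
F8 | step 10 | methyl 2-[(3R,5S)-5-[(2E,4Z)-7-hydroxyhepta-2,4-dien-1-yl]-3,5-dimethyl-1,2-dioxolan-3-yl]acetate | OCC/C=C\C=C\C[C@@]1(C)C[C@](C)(CC(=O)OC)OO1
F9 | step 17 | methyl 2-[(3R,5S)-3,5-dimethyl-5-(oct-7-yn-1-yl)-1,2-dioxolan-3-yl]acetate | C#CCCCCCC[C@@]1(C)C[C@](C)(CC(=O)OC)OO1
F10 | step 17 | methyl 2-[(3R,5S)-3,5-dimethyl-5-[(7E)-8-(4,4,5,5-tetramethyl-1,3,2-dioxaborolan-2-yl)oct-7-en-1-yl]-1,2-dioxolan-3-yl]acetate | CC1(C)OB(/C=C/CCCCCC[C@@]2(C)C[C@](C)(CC(=O)OC)OO2)OC1(C)C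
F11 | step 17 | (3Z)-hex-3-enal | CC/C=C\CC=O
F12 | step 17 | (1E,4Z)-1-iodohepta-1,4-diene | CC/C=C\C/C=C/I
F0 | step 18 | none | none
A1 | alternative 1 | 7-[(3S,5S)-5-(2-{[tert-butyl(diphenyl)silyl]oxy}ethyl)-3,5-dimethyl-1,2-dioxolan-3-yl]heptyl acetate (would form as the racemate) | CC(=O)OCCCCCCC[C@@]1(C)C[C@](C)(CCO[Si](c2ccccc2)(c2ccccc2)C(C)(C)C)OO1
A2 | alternative 1 | 8-methoxy-8-[(triethylsilyl)peroxy]nonyl acetate (racemic) | CC(=O)OCCCCCCCC(C)(OC)OO[Si](CC)(CC)CC
A3 | alternative 1 | tert-butyl[(3-methylbut-3-en-1-yl)oxy]diphenylsilane | C=C(C)CCO[Si](c1ccccc1)(c1ccccc1)C(C)(C)C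
A4 | alternative 2 | 2,2′-[(3S,5S)-3,5-dimethyl-1,2-dioxolane-3,5-diyl]diethanol | OCC[C@@]1(C)C[C@](C)(CCO)OO1
A5 | alternative 2 | 2,2′-methanediylbis[(2R)-2-methyloxetane] | O1CC[C@]1(C)C[C@@]2(C)CCO2
A6 | alternative 3 | methyl 2-[(3R,5S)-5-(2-{[tert-butyl(diphenyl)silyl]oxy}ethyl)-3,5-dimethyl-1,2-dioxolan-3-yl]acetate | CC(C)(C)[Si](c1ccccc1)(c1ccccc1)OCC[C@@]1(C)C[C@](C)(CC(=O)OC)OO1
A7 | alternative 3 | tert-butyl{[(3R)-3-hydroperoxy-3,5-dimethylhex-5-en-1-yl]oxy}diphenylsilane | CC(C)(C)[Si](c1ccccc1)(c1ccccc1)OCC[C@@](OO)(C)CC(C)=C
A8 | alternative 3 | monomethyl oxalate (2-methoxy-2-oxoacetic acid) | COC(=O)C(=O)O
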